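**Plan**
- Retrosynthesis: the C2 stereocentre is traced back to the flavone C2=C3 bond; ring C is then cut at C3–C4 and at O1–C8a, which gives an aryl ester; the ester C(=O)–O bond, the C8–prenyl bond and the C5'–C(CH3)2 bond are cut last, back to two aryl bromides.
- Forward: the ring A acid (2-fluoro, 3-prenyl, 4,6-bis-MOM) is built from 5-fluororesorcinol and the ring B ketone from 5'-bromo-2'-hydroxyacetophenone; the two are joined as an ester through O2' of ring B.
- Ring C arises last, in one base-mediated operation: O→C aroyl shift (C3–C4), then displacement of fluoride at C8a by the enolate oxygen (O1–C8a), giving the flavone.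
- Enabling feature: the free 2'-hydroxyl of ring B, ortho to the carbon that bears C2, is a traceless tether that brings the ring A aroyl carbon (C4) to the acetyl methyl (C3) through a six-membered transition state; C8a lies ortho to C4 and meta to both ring A oxygens, so a fluoride there is displaced readily.
- Helpers: the fluoride leaves in the key step, the tether becomes the 2'-OH of the target, and the flavone oxidation level is taken out by reduction.
- Stereochemistry: C2 (S) comes from ligand-controlled conjugate hydride delivery by a chiral bisphosphine copper hydride; the MOM groups are removed last.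

Key step: step 8

Assumption: (S)-DTBM-SEGPHOS is taken to deliver hydride to the face of C2 that gives the (2S) product; the sense would be checked on a model flavone and the ligand antipode used if it is the opposite.

**Step 1**
Reactants: 1 5-fluorobenzene-1,3-diol (5-fluororesorcinol)
Product: 3 2-fluoro-4,6-dihydroxybenzaldehyde, via iminium chloride 2 (not isolated)
Conditions: POCl3, DMF, MeCN, −15 °C to rt; then H2O, 50 °C
Reagents that add atoms: N,N-dimethylformamide, CN(C)C=O (formyl carbon); water, O (carbonyl oxygen)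
Why: Vilsmeier–Haack formylation of a resorcinol should go to the carbon ortho to one hydroxyl and para to the other (here the one next to fluorine), the site between the two hydroxyls being the more hindered one.

**Step 2**
Reactants: 3 2-fluoro-4,6-dihydroxybenzaldehyde
Product: 4 3-bromo-2-fluoro-4,6-dihydroxybenzaldehyde
Conditions: NBS (1.0 equiv), MeCN, 0 °C
Reagents that add atoms: N-bromosuccinimide, O=C1CCC(=O)N1Br
Why: Electrophilic aromatic bromination should take place para to the chelated 6-hydroxyl and ortho to the 4-hydroxyl (C3, next to fluorine), as 2,4-dihydroxybenzaldehydes brominate at the corresponding position and not between the two oxygens.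

**Step 3**
Reactants: 4 3-bromo-2-fluoro-4,6-dihydroxybenzaldehyde
Product: 5 3-bromo-2-fluoro-4,6-bis(methoxymethoxy)benzaldehyde
Conditions: NaH (2.5 equiv), MOMCl (2.5 equiv), DMF, 0 °C to rt
Reagents that add atoms: chloromethyl methyl ether, COCCl
Why: O-Alkylation of both sodium phenoxides (Williamson type), NaH being strong enough to engage the hydrogen-bonded 6-hydroxyl as well.

**Step 4**
Reactants: 5 3-bromo-2-fluoro-4,6-bis(methoxymethoxy)benzaldehyde
Product: 6 2-fluoro-4,6-bis(methoxymethoxy)-3-(3-methylbut-2-en-1-yl)benzaldehyde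
Conditions: tributyl(3-methylbut-2-en-1-yl)stannane (1.3 equiv), Pd(PPh3)4 (5 mol%), DMF, 100 °C
Reagents that add atoms: tributyl(3-methylbut-2-en-1-yl)stannane, CC(C)=CC[Sn](CCCC)(CCCC)CCCC
Why: Stille coupling of an aryl bromide with a prenylstannane normally gives the unrearranged (linear) prenyl arene and tolerates the aldehyde, the aryl fluoride and the MOM ethers.

**Step 5**
Reactants: 6 2-fluoro-4,6-bis(methoxymethoxy)-3-(3-methylbut-2-en-1-yl)benzaldehyde
Product: 7 2-fluoro-4,6-bis(methoxymethoxy)-3-(3-methylbut-2-en-1-yl)benzoic acid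
Conditions: NaClO2, NaH2PO4, 2-methyl-2-butene (excess), t-BuOH/H2O, rt
Reagents that add atoms: sodium chlorite, [Na+].[O-]Cl=O
Why: Pinnick oxidation turns the hindered aldehyde into the acid under weakly acidic buffer, the excess alkene scavenger keeping hypochlorous acid away from the prenyl group and the electron-rich ring.

**Step 6**
Reactants: 8 1-(5-bromo-2-hydroxyphenyl)ethan-1-one (5'-bromo-2'-hydroxyacetophenone)
Product: 9 1-[2-hydroxy-5-(2-methylbut-3-en-2-yl)phenyl]ethan-1-one
Conditions: 4,4,5,5-tetramethyl-2-(3-methylbut-2-en-1-yl)-1,3,2-dioxaborolane (1.5 equiv), Pd(OAc)2 (2 mol%), biarylphosphine ligand of the γ-selective type (4 mol%, fixed by a short screen), K3PO4 (aq), THF, 40 °C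
Reagents that add atoms: 4,4,5,5-tetramethyl-2-(3-methylbut-2-en-1-yl)-1,3,2-dioxaborolane, CC(C)=CCB1OC(C)(C)C(C)(C)O1
Why: In the Suzuki–Miyaura coupling of a 3,3-disubstituted allylboronate, transmetalation with allyl transposition puts palladium on the tertiary carbon, and a ligand that makes reductive elimination faster than allyl isomerisation should give the branched (γ) product, that is the 1,1-dimethylallyl arene, with ketone and phenoxide tolerated.

**Step 7**
Reactants: 7 2-fluoro-4,6-bis(methoxymethoxy)-3-(3-methylbut-2-en-1-yl)benzoic acid; 9 1-[2-hydroxy-5-(2-methylbut-3-en-2-yl)phenyl]ethan-1-one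
Product: 10 2-acetyl-4-(2-methylbut-3-en-2-yl)phenyl 2-fluoro-4,6-bis(methoxymethoxy)-3-(3-methylbut-2-en-1-yl)benzoate
Conditions: DCC (1.2 equiv), DMAP (0.2 equiv), CH2Cl2, 0 °C to rt
Reagents that add atoms: none
Why: Steglich esterification through the acylpyridinium ion acylates the phenol under neutral conditions that leave the MOM ethers, the fluoride and both alkenes untouched.

**Step 8**
Reactants: 10 2-acetyl-4-(2-methylbut-3-en-2-yl)phenyl 2-fluoro-4,6-bis(methoxymethoxy)-3-(3-methylbut-2-en-1-yl)benzoate
Product: 12 2-[2-hydroxy-5-(2-methylbut-3-en-2-yl)phenyl]-5,7-bis(methoxymethoxy)-8-(3-methylbut-2-en-1-yl)-4H-chromen-4-one, via 1,3-diketone 11 (not isolated)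
Conditions: KOt-Bu (2.2 equiv), DMF, 0 °C to rt, then 80 °C; aq. NH4Cl
Reagents that add atoms: none
Why: KOt-Bu forms the methyl ketone enolate of 10, which attacks the neighbouring aryl ester carbonyl through a six-membered cyclic transition state and expels the ring B phenoxide (Baker–Venkataraman O→C aroyl shift), so that C3–C4 is made and the 1,3-diketonate 11 results. On warming, the enolate oxygen on C2 of 11 adds to the fluorine-bearing carbon C8a, ortho to the new C4 ketone, and fluoride leaves from the Meisenheimer anion (intramolecular SNAr, the closest known type being the base-mediated cyclisation of 1-(2-fluoroaryl)-1,3-diketones to chromones), so that O1–C8a is made. Ring C, the only ring closed, forms as a six-membered ring by 6-endo-trig attack of oxygen on C8a of the vinylogous acyl fluoride C8a=C4a–C4=O (addition–elimination), while the acyl shift itself closes no ring. No stereocentre is created: C2 is trigonal in 12 and is set in step 10. The step needs O-arylation by the diketonate oxygen and not by the liberated 2'-phenoxide, which is secured because the phenoxide would have to close an eight-membered ring and because dehydrative closure of the phenol onto C4 needs acid; it also needs a C8a open to SNAr, secured by the ortho carbonyl and by both MOM ethers being meta to C8a, so that they do not donate into the carbon under attack. The acetyl methyl is the only enolisable position of 10, so the acyl shift has one possible regiochemistry.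

**Step 9**
Reactants: 12 2-[2-hydroxy-5-(2-methylbut-3-en-2-yl)phenyl]-5,7-bis(methoxymethoxy)-8-(3-methylbut-2-en-1-yl)-4H-chromen-4-one
Product: 13 5,7-bis(methoxymethoxy)-2-[2-(methoxymethoxy)-5-(2-methylbut-3-en-2-yl)phenyl]-8-(3-methylbut-2-en-1-yl)-4H-chromen-4-one
Conditions: MOMCl (1.5 equiv), i-Pr2NEt (2 equiv), CH2Cl2, 0 °C to rt
Reagents that add atoms: chloromethyl methyl ether, COCCl
Why: Alkylation of the unhindered 2'-phenol removes the only acidic proton, which would otherwise consume copper hydride and could bind copper next to C2 in the following step.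

**Step 10**
Reactants: 13 5,7-bis(methoxymethoxy)-2-[2-(methoxymethoxy)-5-(2-methylbut-3-en-2-yl)phenyl]-8-(3-methylbut-2-en-1-yl)-4H-chromen-4-one
Product: 15 (2S)-5,7-bis(methoxymethoxy)-2-[2-(methoxymethoxy)-5-(2-methylbut-3-en-2-yl)phenyl]-8-(3-methylbut-2-en-1-yl)-2,3-dihydro-4H-chromen-4-one, via silyl enol ether 14 (not isolated)
Conditions: Cu(OAc)2 (5 mol%), (S)-DTBM-SEGPHOS (5.5 mol%), (EtO)2MeSiH (2 equiv), toluene, 0 °C to rt; then 1 M citric acid (aq), THF, 0 °C
Reagents that add atoms: none
Why: Copper hydride asymmetric conjugate reduction of the chromone C2=C3 bond should deliver hydride to C2 inside the chiral bisphosphine pocket, which sets the (2S) centre by ligand control, while the product stays masked as silyl enol ether 14 until the mild acidic work-up (no 1,2-reduction, no base-induced ring opening) and the isolated prenyl and 1,1-dimethylallyl alkenes have no productive pathway with the copper hydride.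

**Step 11**
Reactants: 15 (2S)-5,7-bis(methoxymethoxy)-2-[2-(methoxymethoxy)-5-(2-methylbut-3-en-2-yl)phenyl]-8-(3-methylbut-2-en-1-yl)-2,3-dihydro-4H-chromen-4-one
Product: 16 (2S)-5,7-dihydroxy-2-[2-hydroxy-5-(2-methylbut-3-en-2-yl)phenyl]-8-(3-methylbut-2-en-1-yl)-2,3-dihydro-4H-chromen-4-one
Conditions: 3 M HCl (aq), MeOH, 40 °C
Reagents that add atoms: none
Why: Acid-catalysed acetal exchange with methanol should remove the three MOM groups under conditions mild enough to avoid ring opening and reclosure at C2 (racemisation) and cyclisation of the prenyl group onto the 7-hydroxyl.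

**Compound list**
1 | 5-fluorobenzene-1,3-diol | Oc1cc(O)cc(F)c1 | starting material
2 | [(2-fluoro-4,6-dihydroxyphenyl)methylidene]dimethylammonium chloride | C[N+](C)=Cc1c(F)cc(O)cc1O.[Cl-] | intermediate (not isolated)
3 | 2-fluoro-4,6-dihydroxybenzaldehyde | O=Cc1c(F)cc(O)cc1O | intermediate
4 | 3-bromo-2-fluoro-4,6-dihydroxybenzaldehyde | O=Cc1c(F)c(Br)c(O)cc1O | intermediate
5 | 3-bromo-2-fluoro-4,6-bis(methoxymethoxy)benzaldehyde | O=Cc1c(F)c(Br)c(OCOC)cc1OCOC | intermediate
6 | 2-fluoro-4,6-bis(methoxymethoxy)-3-(3-methylbut-2-en-1-yl)benzaldehyde | O=Cc1c(F)c(CC=C(C)C)c(OCOC)cc1OCOC | intermediate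
7 | 2-fluoro-4,6-bis(methoxymethoxy)-3-(3-methylbut-2-en-1-yl)benzoic acid | OC(=O)c1c(F)c(CC=C(C)C)c(OCOC)cc1OCOC | intermediate
8 | 1-(5-bromo-2-hydroxyphenyl)ethan-1-one | CC(=O)c1cc(Br)ccc1O | starting material
9 | 1-[2-hydroxy-5-(2-methylbut-3-en-2-yl)phenyl]ethan-1-one | CC(=O)c1cc(C(C)(C)C=C)ccc1O | intermediate
10 | 2-acetyl-4-(2-methylbut-3-en-2-yl)phenyl 2-fluoro-4,6-bis(methoxymethoxy)-3-(3-methylbut-2-en-1-yl)benzoate | CC(=O)c1cc(C(C)(C)C=C)ccc1OC(=O)c1c(F)c(CC=C(C)C)c(OCOC)cc1OCOC | intermediate
11 | 1-[2-fluoro-4,6-bis(methoxymethoxy)-3-(3-methylbut-2-en-1-yl)phenyl]-3-[2-hydroxy-5-(2-methylbut-3-en-2-yl)phenyl]propane-1,3-dione | O=C(CC(=O)c1cc(C(C)(C)C=C)ccc1O)c1c(F)c(CC=C(C)C)c(OCOC)cc1OCOC | intermediate (not isolated)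
12 | 2-[2-hydroxy-5-(2-methylbut-3-en-2-yl)phenyl]-5,7-bis(methoxymethoxy)-8-(3-methylbut-2-en-1-yl)-4H-chromen-4-one | C=CC(C)(C)c1ccc(O)c(C2=CC(=O)c3c(OCOC)cc(OCOC)c(CC=C(C)C)c3O2)c1 | intermediate
13 | 5,7-bis(methoxymethoxy)-2-[2-(methoxymethoxy)-5-(2-methylbut-3-en-2-yl)phenyl]-8-(3-methylbut-2-en-1-yl)-4H-chromen-4-one | C=CC(C)(C)c1ccc(OCOC)c(C2=CC(=O)c3c(OCOC)cc(OCOC)c(CC=C(C)C)c3O2)c1 | intermediate
14 | (2S)-4-{[diethoxy(methyl)silyl]oxy}-5,7-bis(methoxymethoxy)-2-[2-(methoxymethoxy)-5-(2-methylbut-3-en-2-yl)phenyl]-8-(3-methylbut-2-en-1-yl)-2H-chromene | C=CC(C)(C)c1ccc(OCOC)c([C@@H]2C=C(O[Si](C)(OCC)OCC)c3c(OCOC)cc(OCOC)c(CC=C(C)C)c3O2)c1 | intermediate (not isolated)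
15 | (2S)-5,7-bis(methoxymethoxy)-2-[2-(methoxymethoxy)-5-(2-methylbut-3-en-2-yl)phenyl]-8-(3-methylbut-2-en-1-yl)-2,3-dihydro-4H-chromen-4-one | C=CC(C)(C)c1ccc(OCOC)c([C@@H]2CC(=O)c3c(OCOC)cc(OCOC)c(CC=C(C)C)c3O2)c1 | intermediate
16 | (2S)-5,7-dihydroxy-2-[2-hydroxy-5-(2-methylbut-3-en-2-yl)phenyl]-8-(3-methylbut-2-en-1-yl)-2,3-dihydro-4H-chromen-4-one | C=CC(C)(C)c1ccc(O)c([C@@H]2CC(=O)c3c(O)cc(O)c(CC=C(C)C)c3O2)c1 | target

**Step count**
Total: 11 steps. Longest linear sequence: 10 steps (steps 1–5 and 7–11, from compound 1).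

**Steps most likely to fail**

1. Step 10. Hydride transfer to the electron-rich flavone with its ortho-substituted 2-aryl group may be slow, the facial selectivity may be poor, or the carbonyl may be reduced as well. Fallback (resolution in place of asymmetric catalysis): from 13, conjugate reduction with LiBH(s-Bu)3 in THF at −78 °C would give the racemic tris-MOM flavanone F1. Asymmetric transfer hydrogenation of F1 with RuCl(p-cymene)[(R,R)-TsDPEN] (or its antipode, whichever consumes the (2R)-ketone) and HCO2H/Et3N, stopped near half conversion, would reduce the (2R)-enantiomer to the cis-(2R,4R)-flavan-4-ol F2. The untouched (2S)-ketone is separated by chromatography, and the route is rejoined at 15.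

2. Step 8. Intermolecular cleavage of the hindered aryl ester may outrun the acyl shift, the liberated 2'-phenoxide may divert the diketonate into closure on C4, or fluoride displacement on the alkoxy-rich ring may stall. Fallback (intermolecular C-acylation in place of the tethered shift, with no free phenoxide present): 9 is protected with MOMCl and i-Pr2NEt as the MOM ether of the ring B ketone F3, and 7 is activated with 1,1'-carbonyldiimidazole in THF as the acyl imidazolide F4. The lithium enolate of F3 (LiN(SiMe3)2, 2.2 equiv, THF, −78 °C) is acylated on carbon by F4 to give the 2'-MOM-protected 1,3-diketone F5. Heating F5 with K2CO3 in DMF at 100 °C closes ring C by fluoride displacement and gives 13 directly, so that step 9 is no longer needed.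

3. Step 6. Coupling may occur through the primary allyl terminus and give the linear prenyl arene, or the boronate may add to the ketone. Fallback (copper-mediated allylic substitution in place of cross-coupling): 8 is silylated on both oxygens (TBSOTf, Et3N, CH2Cl2) to the aryl silyl ether/silyl enol ether F6. Bromine–lithium exchange (t-BuLi, THF, −78 °C) and MgBr2·OEt2 give the aryl Grignard reagent, which with CuBr·SMe2 attacks the γ-carbon of 3-methylbut-2-en-1-yl pyridine-2-carboxylate F7 (from 3-methylbut-2-en-1-ol and pyridine-2-carboxylic acid, DCC, DMAP) with allyl transposition to give the bis-silylated 1,1-dimethylallyl arene F8. TBAF/AcOH in THF removes both silyl groups and returns 9.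

**Further compounds**
F1 | step 10 | rac-5,7-bis(methoxymethoxy)-2-[2-(methoxymethoxy)-5-(2-methylbut-3-en-2-yl)phenyl]-8-(3-methylbut-2-en-1-yl)-2,3-dihydro-4H-chromen-4-one | C=CC(C)(C)c1ccc(OCOC)c(C2CC(=O)c3c(OCOC)cc(OCOC)c(CC=C(C)C)c3O2)c1
F2 | step 10 | (2R,4R)-5,7-bis(methoxymethoxy)-2-[2-(methoxymethoxy)-5-(2-methylbut-3-en-2-yl)phenyl]-8-(3-methylbut-2-en-1-yl)-3,4-dihydro-2H-chromen-4-ol | C=CC(C)(C)c1ccc(OCOC)c([C@H]2C[C@@H](O)c3c(OCOC)cc(OCOC)c(CC=C(C)C)c3O2)c1
F3 | step 8 | 1-[2-(methoxymethoxy)-5-(2-methylbut-3-en-2-yl)phenyl]ethan-1-one | CC(=O)c1cc(C(C)(C)C=C)ccc1OCOC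
F4 | step 8 | [2-fluoro-4,6-bis(methoxymethoxy)-3-(3-methylbut-2-en-1-yl)phenyl](1H-imidazol-1-yl)methanone | O=C(n1ccnc1)c1c(F)c(CC=C(C)C)c(OCOC)cc1OCOC
F5 | step 8 | 1-[2-fluoro-4,6-bis(methoxymethoxy)-3-(3-methylbut-2-en-1-yl)phenyl]-3-[2-(methoxymethoxy)-5-(2-methylbut-3-en-2-yl)phenyl]propane-1,3-dione | O=C(CC(=O)c1cc(C(C)(C)C=C)ccc1OCOC)c1c(F)c(CC=C(C)C)c(OCOC)cc1OCOC
F6 | step 6 | {4-bromo-2-[1-(tert-butyldimethylsilyloxy)ethenyl]phenoxy}(tert-butyl)dimethylsilane | C=C(O[Si](C)(C)C(C)(C)C)c1cc(Br)ccc1O[Si](C)(C)C(C)(C)C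
F7 | step 6 | 3-methylbut-2-en-1-yl pyridine-2-carboxylate | CC(C)=CCOC(=O)c1ccccn1
F8 | step 6 | tert-butyl{2-[1-(tert-butyldimethylsilyloxy)ethenyl]-4-(2-methylbut-3-en-2-yl)phenoxy}dimethylsilane | C=C(O[Si](C)(C)C(C)(C)C)c1cc(C(C)(C)C=C)ccc1O[Si](C)(C)C(C)(C)C
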